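The runs come from a simulation from invented constants, noise included.

The meeting opened on the plateau. A single-handed catalyst joins partner to left-handed substrate, and the question was how much left-handed product each new flask holds at 4.0 d.

| setting | delta | zeta | alpha | violet | amber | blue | red |
|---|---|---|---|---|---|---|---|
| left-handed substrate | 0.40 M | 0.40 M | 0.40 M | 0.40 M | 0.40 M | 0.40 M | 0.40 M |
| right-handed substrate | 0.40 M | 0.40 M | 0.40 M | 0.40 M | 0.40 M | 0.40 M | 0.40 M |
| partner | 1.1 equiv | 1.1 equiv | 1.6 equiv | 0.360 equiv | 0.360 equiv | 4.40 equiv | 1.10 equiv |
| catalyst | 0.026 mol% | 0.31 mol% | 0.1 mol% | 0.15 mol% | 0.03 mol% | 0.4 mol% | 0.1 mol% |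
| remark | run made earlier | run made earlier | run made earlier |  |  |  |  |
| time |  |  |  | 4.0 d | 4.0 d | 4.0 d | 4.0 d |

| run | time / d | left-handed product / % | left-handed substrate / % |
|---|---|---|---|
| delta | 0.208 | 3.1 | 46.6 |
| delta | 0.500 | 0 | 47.6 |
| delta | 1.25 | 2.9 | 47.1 |
| delta | 3.00 | 3.3 | 45.8 |
| zeta | 0.208 | 7.9 | 43.1 |
| zeta | 0.500 | 13.9 | 38.0 |
| zeta | 1.25 | 16.7 | 34.5 |
| zeta | 3.00 | 18.3 | 31.2 |
| alpha | 0.625 | 8.4 | 45.0 |
| alpha | 1.25 | 8.3 | 40.6 |
| alpha | 2.00 | 10.6 | 39.9 |
| alpha | 3.00 | 9.6 | 37.2 |

(readings scatter by 1 percentage point)

- ranking by amount of left-handed product, in percent of the left-handed substrate and right-handed substrate together charged, from high to low, at 4.0 d (violet / amber / blue / red)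
- the amount of left-handed product, in percent of the left-handed substrate and right-handed substrate together charged of the flask you put first, at 4.0 d
- the amount of left-handed product, in percent of the left-handed substrate and right-handed substrate together charged of the flask you put last, at 4.0 d

I, keeping the minutes, proposed working in logarithms and taking each run's last reading as what its recipe holds at the asked time. From delta to zeta, both at 1.1 equiv, the fraction of the charge found as left-handed product rises 0.691 decades per decade of catalyst. That line gives 8.37% at 0.1 mol%. Alpha, at that loading with 1.6 equiv, read 9.6%, which gives 0.365 for the partner slope, the decades of left-handed product gained per decade of partner at fixed catalyst. I conceded that this rests on one reading with a scatter of 1 percentage point, so it is rough.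

My reckoning put blue at 36.2%, red at 8.37%, violet at 7.37% and amber at 2.42%. My reckoning thus had red above violet, by a narrow 1 point.

The forecast argued for blue > violet > red > amber, with 23% on top and 3.5% at the bottom, holding that “Partner has little visible effect”. We differed on blue's amount and on red against violet.

The flasks gave blue > red > violet > amber, with blue at 35.1%, red at 10.3%, violet at 7.31% and amber at 2.46%.

    partner + catalyst + left-handed substrate → catalyst + left-handed product (k = 88.0 /M²/h)
    partner + catalyst + right-handed substrate → catalyst + right-handed product (k = 35.0 /M²/h)
    2 partner → self-condensation product (k = 0.150 /M/h)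

In amber at 4.00 d, partner goes to self-condensation product at 1.5 times the rate at which it goes to left-handed product. In blue, partner is the limiting reagent: 0.26% of its charge stands at 4.00 d, against 30% of the left-handed substrate. Carried to blue, the partner slope raises the 20.8% of the red recipe with 0.4 mol% of catalyst to 34.5% at blue's 4.40 equiv; blue gives 35.1%. For amber's recipe with 0.12 mol% of catalyst, the slopes give 6.32%; that flask gives 6.55%.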